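The plan cuts C6–C7 and C7–C11 of the cis-disubstituted gem-dimethylcyclopropane (C6, C7, C11). C6 hangs on ring carbon C5, the neighbour of cyclopentanone carbonyl C1. C7 bears chain carbon C8. A temporary ester bridge C1–O–C8(=O) can therefore hold a C7 carbene above an isobutenyl group on C5. One rhodium-catalysed [2+1] addition then closes the cyclopropane and a six-membered lactone together and sets C6 and C7. The precursor is the diazoacetate of a cis-2-isobutenylcyclopentanol that already carries quaternary C4 and benzylic C7′, both set by one Ireland–Claisen rearrangement. Lactone reduction later returns C1 to a ketone and makes C8 the aldehyde from which the oxobutyl chain grows.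

Key step: step 12

Atom labels: five-membered ring C1 (carbonyl or carbinol carbon), C2, C3, C4 (quaternary), C5. Cyclopropane C6 (on C5), C7 (bears C8), C11 (CMe2). Chain C8–C9–C10(=O)–CH3. C7′ is the benzylic CH and C8′ its CH2 (the carboxyl carbon in 5–9).
Assumption: 1 is taken as a catalogue compound, and ester 6 is assumed to enolise in THF–DMPU, as arylacetates generally do, to the enolate with aryl cis to O-metal.
Remark: C4, C5 and C7′ of 19 and 20, and C6 and C7 of 20, map onto 26 without inversion. The C1–O bond is cis to C6 and trans to the C7′ branch.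

Step 1
Reactants: 1 2-bromo-3-methylcyclopent-2-en-1-one; 2 2-methylprop-1-enylboronic acid pinacol ester
Product: 3 3-methyl-2-(2-methylprop-1-enyl)cyclopent-2-en-1-one
Conditions: PdCl2(dppf) (3 mol %), K2CO3, dioxane–H2O, 80 °C
Reagents that add atoms: none
Why: Suzuki–Miyaura coupling: the electron-poor C–Br bond of an α-bromoenone adds readily to zerovalent palladium and the alkenylboronate transfers its isobutenyl group, so C5–C6 is made on the simplest substrate and no stereocentre is involved.

Step 2
Reactants: 3 3-methyl-2-(2-methylprop-1-enyl)cyclopent-2-en-1-one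
Product: 4 (1R)-3-methyl-2-(2-methylprop-1-enyl)cyclopent-2-en-1-ol
Conditions: (S)-2-methyl-CBS-oxazaborolidine (15 mol %), catecholborane, toluene, −78 °C
Reagents that add atoms: none
Why: Corey–Bakshi–Shibata reduction: the ketone binds the catalyst boron away from the branched alkenyl side (C5, large) and towards C2H2 (small), so the (S)-catalyst should deliver hydride 1,2 to the face that gives the (R)-carbinol at C1, and catecholborane at low temperature leaves the diene alone.

Step 3
Reactants: 4 (1R)-3-methyl-2-(2-methylprop-1-enyl)cyclopent-2-en-1-ol; 5 2,4,6-trimethoxyphenylacetic acid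
Product: 6 (1R)-3-methyl-2-(2-methylprop-1-enyl)cyclopent-2-en-1-yl 2-(2,4,6-trimethoxyphenyl)acetate
Conditions: EDC·HCl, DMAP (cat.), CH2Cl2, 0 °C → rt
Reagents that add atoms: none
Why: Steglich-type carbodiimide esterification runs under weakly basic conditions that the easily ionised dienol tolerates, and it leaves the C1–O bond and its configuration untouched.

Step 4
Reactants: 6 (1R)-3-methyl-2-(2-methylprop-1-enyl)cyclopent-2-en-1-yl 2-(2,4,6-trimethoxyphenyl)acetate
Product: 9 (2R)-2-[(1R)-1-methyl-2-(2-methylprop-1-enyl)cyclopent-2-en-1-yl]-2-(2,4,6-trimethoxyphenyl)acetic acid, via Z-silyl ketene acetal 7 (not isolated), via trimethylsilyl ester 8 (not isolated)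
Conditions: LDA, THF–DMPU, −78 °C; Me3SiCl; → rt, then 50 °C; aqueous citric acid
Reagents that add atoms: chlorotrimethylsilane, C[Si](C)(C)Cl (its silyl group is present only in 7 and 8)
Why: Ireland–Claisen rearrangement: the ketene acetal with aryl cis to OSiMe3 reacts through a chair, because a boat would stack C8′–OSiMe3 on the isobutenyl-bearing C5; the shift on the face of the C1–O bond carries chirality suprafacially to quaternary C4 (R) and puts the aryl group outward, which gives C7′ (R).

Step 5
Reactants: 9 (2R)-2-[(1R)-1-methyl-2-(2-methylprop-1-enyl)cyclopent-2-en-1-yl]-2-(2,4,6-trimethoxyphenyl)acetic acid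
Product: 10 (2R)-2-[(1R)-1-methyl-2-(2-methylprop-1-enyl)cyclopent-2-en-1-yl]-2-(2,4,6-trimethoxyphenyl)ethan-1-ol
Conditions: LiAlH4, THF, 0 → 40 °C
Reagents that add atoms: none
Why: Hydride reduction of a carboxylic acid: the carboxylate formed first protects C7′ from epimerisation, and the unactivated diene and the aryl ethers are inert to LiAlH4.

Step 6
Reactants: 10 (2R)-2-[(1R)-1-methyl-2-(2-methylprop-1-enyl)cyclopent-2-en-1-yl]-2-(2,4,6-trimethoxyphenyl)ethan-1-ol
Product: 11 p-toluenesulfonate of 10
Conditions: TsCl, Et3N, DMAP (cat.), CH2Cl2, 0 °C → rt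
Reagents that add atoms: p-toluenesulfonyl chloride, Cc1ccc(cc1)S(=O)(=O)Cl
Why: Sulfonylation of a primary alcohol: a tosylate is preferred to a halide because organocopper species displace it by a two-electron SN2 path, so no C8′ radical arises that could cyclise onto the isobutenyl group.

Step 7
Reactants: 11 p-toluenesulfonate of 10
Product: 12 2-{(1R)-3-methyl-1-[(1R)-1-methyl-2-(2-methylprop-1-enyl)cyclopent-2-en-1-yl]butyl}-1,3,5-trimethoxybenzene
Conditions: i-PrMgCl, Li2CuCl4 (5 mol %), THF, −20 °C → rt
Reagents that add atoms: isopropylmagnesium chloride, CC(C)[Mg]Cl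
Why: Copper-catalysed Grignard–tosylate cross-coupling (Kochi–Schlosser type) joins primary C8′ to the isopropyl carbon, completes the isobutyl group without touching C7′, and leaves the unactivated diene alone.

Step 8
Reactants: 12 2-{(1R)-3-methyl-1-[(1R)-1-methyl-2-(2-methylprop-1-enyl)cyclopent-2-en-1-yl]butyl}-1,3,5-trimethoxybenzene
Product: 14 (1S,2S,3R)-3-methyl-2-(2-methylprop-1-enyl)-3-[(1R)-3-methyl-1-(2,4,6-trimethoxyphenyl)butyl]cyclopentan-1-ol, via B-alkyl-9-BBN adduct 13 (not isolated)
Conditions: 9-BBN, THF, rt → 50 °C; then NaOH, H2O2, 0 °C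
Reagents that add atoms: hydrogen peroxide, OO (the C1 oxygen); 9-borabicyclo[3.3.1]nonane, B1C2CCCC1CCC2 (present only in 13)
Why: Hydroboration–oxidation: boron goes to C1, the only unsubstituted diene terminus and remote from C4, whereas the isobutenyl unit could take boron only at crowded internal C6 or at fully substituted C11; syn addition from the methyl face is expected, but neither new centre has to be right because C5 and C1 are reset in steps 9 and 10.

Step 9
Reactants: 14 (1S,2S,3R)-3-methyl-2-(2-methylprop-1-enyl)-3-[(1R)-3-methyl-1-(2,4,6-trimethoxyphenyl)butyl]cyclopentan-1-ol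
Product: 16 (2R,3R)-3-methyl-2-(2-methylprop-1-enyl)-3-[(1R)-3-methyl-1-(2,4,6-trimethoxyphenyl)butyl]cyclopentan-1-one, via C5-epimeric ketone 15 (not isolated)
Conditions: Dess–Martin periodinane, CH2Cl2, 0 °C → rt; aqueous wash; DBU (cat.), CH2Cl2, rt, short contact
Reagents that add atoms: none
Why: Dess–Martin oxidation followed by base-mediated epimerisation: C5 equilibrates through the enolate to the isomer with isobutenyl trans to the large C7′ branch, and catalytic base with short contact is chosen because α-protonation of the dienolate is faster than the γ-protonation that would move the alkene into conjugation.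

Step 10
Reactants: 16 (2R,3R)-3-methyl-2-(2-methylprop-1-enyl)-3-[(1R)-3-methyl-1-(2,4,6-trimethoxyphenyl)butyl]cyclopentan-1-one
Product: 17 (1S,2R,3R)-3-methyl-2-(2-methylprop-1-enyl)-3-[(1R)-3-methyl-1-(2,4,6-trimethoxyphenyl)butyl]cyclopentan-1-ol (OH cis to isobutenyl)
Conditions: LiBH(s-Bu)3, THF, −78 °C; NaOH, H2O2 work-up
Reagents that add atoms: none
Why: Diastereoselective ketone reduction with a bulky trialkylborohydride: the face carrying the adjacent isobutenyl group and the pseudoaxial C4 methyl is shielded, so hydride enters from the other face and the C1 hydroxyl ends cis to isobutenyl, the usual outcome for 2-substituted cyclopentanones.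

Step 11
Reactants: 17 (1S,2R,3R)-3-methyl-2-(2-methylprop-1-enyl)-3-[(1R)-3-methyl-1-(2,4,6-trimethoxyphenyl)butyl]cyclopentan-1-ol
Product: 19 diazoacetate of 17, via bromoacetate 18 (not isolated)
Conditions: BrCH2COBr, NaHCO3, MeCN, 0 °C; extractive work-up; TsNHNHTs, DBU, THF, 0 °C
Reagents that add atoms: bromoacetyl bromide, BrCC(Br)=O; N,N′-ditosylhydrazine, Cc1ccc(cc1)S(=O)(=O)NNS(=O)(=O)c1ccc(C)cc1
Why: O-acylation followed by the N,N′-ditosylhydrazine diazoacetate synthesis: the hydrazine nitrogen is alkylated by the bromoacetate and two base-induced sulfinate eliminations leave the diazo group, all without acid that could close the cis-homoallylic alcohol onto its alkene.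

Step 12
Reactants: 19 diazoacetate of 17
Product: 20 cyclopropane-fused δ-lactone (ring O–C1–C5–C6–C7–C8)
Conditions: Rh2(cap)4 (1 mol %, cap = caprolactamate), CH2Cl2, reflux, 19 added slowly by syringe pump
Reagents that add atoms: none
Why: Loss of N2 at the dirhodium core gives an electrophilic rhodium carbene at C7 that adds to C6=C11 in one concerted, asynchronous [2+1] step; the closest known reaction type is the intramolecular cyclopropanation of homoallylic diazoacetates to 3-oxabicyclo[4.1.0]heptan-2-ones. The three-membered ring closes by this [2+1] addition (C6–C7 and C7–C11), and the six-membered lactone closes in the same event in a 6-exo sense, C6 becoming a ring member while C11 stays outside. C6 is set by rotamer control: the C11 methyl that is Z to C5 would clash with the ring unless the small C5–H eclipses the double bond, and in that rotamer one π face looks at C4 and the other at C1–O, so the short ester tether lets C7 approach only from the latter, which maps onto the C6 configuration of 26. C7 is set by the tether, because the lactone can span C6 and C7 only when C5 and C8 are cis on the cyclopropane. The step needs chemoselectivity for the alkene over C–H insertion and arene attack: C5–H is trans to the ester and out of reach, the arene sits on the opposite ring face, and only C2–H competes, which the electron-rich carboxamidate ligands and the nucleophilic trisubstituted alkene disfavour. Slow addition keeps the diazo concentration low and suppresses carbene dimers.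

Step 13
Reactants: 20 cyclopropane-fused δ-lactone
Product: 21 diol with secondary C1–OH and primary C8–OH
Conditions: LiAlH4, THF, 0 °C
Reagents that add atoms: none
Why: Hydride reduction of a lactone to the 1,5-diol: full reduction is preferred to a lactol, because olefination of a lactol would leave a C1 hydroxyl placed for oxa-Michael closure onto the new enone.

Step 14
Reactants: 21 diol with secondary C1–OH and primary C8–OH
Product: 23 (E)-enone C7–CH=CH–C(=O)CH3 with C1 ketone, via keto aldehyde 22 (not isolated)
Conditions: (COCl)2, DMSO, CH2Cl2, −78 °C; Et3N; then Ph3P=CHC(O)CH3, → rt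
Reagents that add atoms: 1-(triphenylphosphoranylidene)propan-2-one, CC(=O)C=P(c1ccccc1)(c1ccccc1)c1ccccc1
Why: Swern oxidation activates both hydroxyls before base is added, so the keto aldehyde forms without passing through the lactol that would be re-oxidised to 20, and the stabilised ylide added to the same flask undergoes an E-selective Wittig reaction with the aldehyde only, ketones being inert to it.

Step 15
Reactants: 23 (E)-enone C7–CH=CH–C(=O)CH3 with C1 ketone
Product: 24 diketone with the 3-oxobutyl chain on C7 (aryl still 2,4,6-trimethoxyphenyl)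
Conditions: H2 (3 atm), RhCl(PPh3)3 (10 mol %), toluene, rt
Reagents that add atoms: none
Why: Homogeneous hydrogenation adds H2 to the only C=C bond through a dihydride–alkyl sequence that produces neither a free metal enolate (so no reductive aldol of C9 onto the C1 ketone) nor a radical at cyclopropylcarbinyl C8 (so no ring opening), and it leaves ketones and arene untouched.

Step 16
Reactants: 24 diketone with the 3-oxobutyl chain on C7
Product: 25 3,5-diformyl-2,4,6-trimethoxyphenyl diketone
Conditions: Cl2CHOCH3, TiCl4, CH2Cl2, −78 → 0 °C; ice-water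
Reagents that add atoms: dichloromethyl methyl ether, COC(Cl)Cl; water, O
Why: Rieche formylation: the trimethoxyarene is by far the most nucleophilic site, each of its two free positions has two ortho and one para methoxy group so both are formylated, and the low temperature is meant to spare the alkyl cyclopropane and the ketones.

Step 17
Reactants: 25 3,5-diformyl-2,4,6-trimethoxyphenyl diketone
Product: 26 target CNP0217082.3
Conditions: BCl3, CH2Cl2, −78 → 0 °C; aqueous work-up
Reagents that add atoms: none
Why: Chelation-assisted aryl methyl ether cleavage: every methoxy group is ortho to a formyl group, so BCl3 bound to the carbonyl oxygen removes all three methyl groups as chloromethane at low temperature, where the ketones and the unactivated cyclopropane should persist.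

Compound list
1 | 2-bromo-3-methylcyclopent-2-en-1-one | CC1=C(Br)C(=O)CC1 | starting material
2 | 2-methylprop-1-enylboronic acid pinacol ester | CC(C)=CB1OC(C)(C)C(C)(C)O1 | starting material
3 | 3-methyl-2-(2-methylprop-1-enyl)cyclopent-2-en-1-one | CC1=C(C=C(C)C)C(=O)CC1 | intermediate
4 | (1R)-3-methyl-2-(2-methylprop-1-enyl)cyclopent-2-en-1-ol | O[C@@H]1CCC(C)=C1C=C(C)C | intermediate
5 | 2,4,6-trimethoxyphenylacetic acid | COc1cc(OC)c(CC(=O)O)c(OC)c1 | starting material
6 | (1R)-3-methyl-2-(2-methylprop-1-enyl)cyclopent-2-en-1-yl 2-(2,4,6-trimethoxyphenyl)acetate | COc1cc(OC)c(CC(=O)O[C@@H]2CCC(C)=C2C=C(C)C)c(OC)c1 | intermediate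
7 | (Z)-trimethylsilyl ketene acetal of 6, aryl cis to OSiMe3 (not isolated) | COc1cc(OC)c(/C=C(\O[Si](C)(C)C)O[C@@H]2CCC(C)=C2C=C(C)C)c(OC)c1 | intermediate
8 | trimethylsilyl ester of 9 (not isolated) | C[Si](C)(C)OC(=O)[C@@H](c1c(OC)cc(OC)cc1OC)[C@@]1(C)CCC=C1C=C(C)C | intermediate
9 | (2R)-2-[(1R)-1-methyl-2-(2-methylprop-1-enyl)cyclopent-2-en-1-yl]-2-(2,4,6-trimethoxyphenyl)acetic acid | OC(=O)[C@@H](c1c(OC)cc(OC)cc1OC)[C@@]1(C)CCC=C1C=C(C)C | intermediate
10 | (2R)-2-[(1R)-1-methyl-2-(2-methylprop-1-enyl)cyclopent-2-en-1-yl]-2-(2,4,6-trimethoxyphenyl)ethan-1-ol | OC[C@@H](c1c(OC)cc(OC)cc1OC)[C@@]1(C)CCC=C1C=C(C)C | intermediate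
11 | p-toluenesulfonate of 10 | Cc1ccc(cc1)S(=O)(=O)OC[C@@H](c1c(OC)cc(OC)cc1OC)[C@@]1(C)CCC=C1C=C(C)C | intermediate
12 | 2-{(1R)-3-methyl-1-[(1R)-1-methyl-2-(2-methylprop-1-enyl)cyclopent-2-en-1-yl]butyl}-1,3,5-trimethoxybenzene | CC(C)C[C@@H](c1c(OC)cc(OC)cc1OC)[C@@]1(C)CCC=C1C=C(C)C | intermediate
13 | B-alkyl-9-BBN adduct, boron on C1, trans to isobutenyl (not isolated) | C1CC2CCCC(C1)B2[C@H]1CC[C@](C)([C@@H](CC(C)C)c2c(OC)cc(OC)cc2OC)[C@@H]1C=C(C)C | intermediate
14 | (1S,2S,3R)-3-methyl-2-(2-methylprop-1-enyl)-3-[(1R)-3-methyl-1-(2,4,6-trimethoxyphenyl)butyl]cyclopentan-1-ol (OH trans to isobutenyl) | O[C@H]1CC[C@](C)([C@@H](CC(C)C)c2c(OC)cc(OC)cc2OC)[C@@H]1C=C(C)C | intermediate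
15 | (2S,3R)-ketone, isobutenyl cis to the C7′ branch (not isolated) | O=C1CC[C@](C)([C@@H](CC(C)C)c2c(OC)cc(OC)cc2OC)[C@@H]1C=C(C)C | intermediate
16 | (2R,3R)-3-methyl-2-(2-methylprop-1-enyl)-3-[(1R)-3-methyl-1-(2,4,6-trimethoxyphenyl)butyl]cyclopentan-1-one (isobutenyl trans to the C7′ branch) | O=C1CC[C@](C)([C@@H](CC(C)C)c2c(OC)cc(OC)cc2OC)[C@H]1C=C(C)C | intermediate
17 | (1S,2R,3R)-3-methyl-2-(2-methylprop-1-enyl)-3-[(1R)-3-methyl-1-(2,4,6-trimethoxyphenyl)butyl]cyclopentan-1-ol (OH cis to isobutenyl) | O[C@H]1CC[C@](C)([C@@H](CC(C)C)c2c(OC)cc(OC)cc2OC)[C@H]1C=C(C)C | intermediate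
18 | bromoacetate of 17 (not isolated) | BrCC(=O)O[C@H]1CC[C@](C)([C@@H](CC(C)C)c2c(OC)cc(OC)cc2OC)[C@H]1C=C(C)C | intermediate
19 | diazoacetate of 17 (key-step precursor) | [N-]=[N+]=CC(=O)O[C@H]1CC[C@](C)([C@@H](CC(C)C)c2c(OC)cc(OC)cc2OC)[C@H]1C=C(C)C | intermediate
20 | cyclopropane-fused δ-lactone, cis-fused to the cyclopentane at C1–C5 and to the CMe2 cyclopropane at C6–C7, C11 on the face of H1 and H5 (labels 1S,4R,5R,6S,7R,7′R) | O=C1O[C@H]2CC[C@](C)([C@@H](CC(C)C)c3c(OC)cc(OC)cc3OC)[C@H]2[C@H]2[C@@H]1C2(C)C | intermediate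
21 | diol, C1 secondary and C8 primary alcohol, cis-cyclopropane (labels 1S,4R,5R,6R,7R,7′R) | OC[C@@H]1[C@H]([C@H]2[C@@H](O)CC[C@]2(C)[C@@H](CC(C)C)c2c(OC)cc(OC)cc2OC)C1(C)C | intermediate
22 | keto aldehyde, C1 ketone and C8 aldehyde (labels 4R,5R,6R,7R,7′R; not isolated) | O=C[C@@H]1[C@H]([C@H]2C(=O)CC[C@]2(C)[C@@H](CC(C)C)c2c(OC)cc(OC)cc2OC)C1(C)C | intermediate
23 | (E)-enone C7–CH=CH–C(=O)CH3 with C1 ketone (labels 4R,5R,6R,7R,7′R) | CC(=O)/C=C/[C@@H]1[C@H]([C@H]2C(=O)CC[C@]2(C)[C@@H](CC(C)C)c2c(OC)cc(OC)cc2OC)C1(C)C | intermediate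
24 | diketone with 3-oxobutyl chain, aryl = 2,4,6-trimethoxyphenyl | CC(=O)CC[C@@H]1[C@H]([C@H]2C(=O)CC[C@]2(C)[C@@H](CC(C)C)c2c(OC)cc(OC)cc2OC)C1(C)C | intermediate
25 | diketone, aryl = 3,5-diformyl-2,4,6-trimethoxyphenyl | CC(=O)CC[C@@H]1[C@H]([C@H]2C(=O)CC[C@]2(C)[C@@H](CC(C)C)c2c(OC)c(C=O)c(OC)c(C=O)c2OC)C1(C)C | intermediate
26 | CNP0217082.3 (labels 4R,5R,6R,7R,7′R) | CC(=O)CC[C@@H]1[C@H]([C@H]2C(=O)CC[C@]2(C)[C@@H](CC(C)C)c2c(O)c(C=O)c(O)c(C=O)c2O)C1(C)C | target

Total step count: 17. Longest linear sequence: 17 steps (1 → 26); 2 and 5 enter as purchased compounds.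

Steps most likely to fail

Step 12 (key step). The carbene may be diverted into C–H insertion at C2 or into dimerisation, or it may add through the minor rotamer with loss of facial control. The fallback transfers an isopropylidene unit to an unsaturated lactone instead of adding a carbene to the isobutenyl group. It sets out from 17 and comes back at 20.
- Acylation of 17 with acryloyl chloride and Et3N gives the acrylate ester F1.
- Ring-closing metathesis with the second-generation Grubbs catalyst in refluxing toluene joins the acrylate CH to C6, expels 2-methylpropene and gives the cis-fused α,β-unsaturated δ-lactone F2.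
- Diphenylsulfonium isopropylide (isopropyldiphenylsulfonium tetrafluoroborate, LDA, DME, −78 °C) adds to C6 from the convex face, which is the face of H1 and H5, and closes onto C7. This should give 20 with the same configuration.

Step 4. Selectivity at C7′ may erode through the other ketene acetal geometry or a boat pathway, and the rearrangement at the crowded C4 terminus may be slow, allowing the enolate or ketene acetal to decompose. The fallback fixes the vinyl ether geometry in a separate reagent. It sets out from 4 and comes back at 10.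
- Takai olefination of 2,4,6-trimethoxybenzaldehyde (CHI3, CrCl2, THF) gives the (E)-vinyl iodide F3.
- Copper-catalysed C–O coupling of F3 with 4 (CuI, 3,4,7,8-tetramethyl-1,10-phenanthroline, Cs2CO3, toluene, 80 °C) gives the allyl (E)-styryl ether F4.
- Further heating in xylene brings about the aliphatic Claisen rearrangement through the same chair and gives the aldehyde F5.
- NaBH4 in MeOH reduces F5 to 10.

Step 7. Displacement at the β-branched C8′ may be slow, so that elimination towards C7′ or participation of an ortho-methoxy oxygen wins. The fallback reverses the polarity at C8′. It sets out from 10 and comes back at 12.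
- An Appel reaction (I2, PPh3, imidazole) gives the primary iodide F6.
- Zinc dust and LiCl in THF insert to give the alkylzinc iodide F7.
- Negishi coupling with 2-bromopropene (Pd(PPh3)4, THF, 50 °C) gives the methallyl compound F8.
- H2 with RhCl(PPh3)3 saturates the 1,1-disubstituted alkene of F8 in preference to the hindered trisubstituted diene and gives 12.

Further compounds
F1 | step 12 | acrylate ester of 17 | C=CC(=O)O[C@H]1CC[C@](C)([C@@H](CC(C)C)c2c(OC)cc(OC)cc2OC)[C@H]1C=C(C)C
F2 | step 12 | cis-fused α,β-unsaturated δ-lactone (C6=C7) | O=C1O[C@H]2CC[C@](C)([C@@H](CC(C)C)c3c(OC)cc(OC)cc3OC)[C@H]2C=C1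
F3 | step 4 | (E)-2-(2-iodoethenyl)-1,3,5-trimethoxybenzene | COc1cc(OC)c(/C=C/I)c(OC)c1
F4 | step 4 | (1R)-3-methyl-2-(2-methylprop-1-enyl)cyclopent-2-en-1-yl (E)-2-(2,4,6-trimethoxyphenyl)ethenyl ether | COc1cc(OC)c(/C=C/O[C@@H]2CCC(C)=C2C=C(C)C)c(OC)c1
F5 | step 4 | (2R)-2-[(1R)-1-methyl-2-(2-methylprop-1-enyl)cyclopent-2-en-1-yl]-2-(2,4,6-trimethoxyphenyl)acetaldehyde | O=C[C@@H](c1c(OC)cc(OC)cc1OC)[C@@]1(C)CCC=C1C=C(C)C
F6 | step 7 | primary iodide from 10 | IC[C@@H](c1c(OC)cc(OC)cc1OC)[C@@]1(C)CCC=C1C=C(C)C
F7 | step 7 | alkylzinc iodide from F6 | I[Zn]C[C@@H](c1c(OC)cc(OC)cc1OC)[C@@]1(C)CCC=C1C=C(C)C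
F8 | step 7 | methallyl compound (C8′H2–C(CH3)=CH2) | C=C(C)C[C@@H](c1c(OC)cc(OC)cc1OC)[C@@]1(C)CCC=C1C=C(C)C
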